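**Plan**

- Feature: number the oxolane O1, C2 (trimethoxyphenyl), C3 (CH2OH), C4 (carbinol arm), C5 (H2). C5 is a bare O–CH2 unit, so it can come from formaldehyde. C2 is benzylic and C4 lies next to a carbon that can be a carbonyl, so C2 and C4 can be joined by a temporary cyclopropane bond, and the C3 CH2O arm and the C4 carbonyl by a temporary γ-lactone.
- Retrosynthesis, in order: the carbinol C–H (ketone reduction), C4 epimerisation, the aryl–C(O) bond (aryllithium plus lactone), C4–CO2Me (Krapcho), then O1–C2 and C4–C5 together ([3+2] of formaldehyde across the cyclopropane), then the lactone C–O, the two cyclopropane bonds at C4 (alkene plus malonate carbene) and the aryl–alkyne bond.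
- Forward: aryl alkyne, (Z)-alkene, cyclopropane, lactone ring, oxolane ring (key step), opening of the lactone by the second arene, reduction.
- Stereochemistry: C3 and the cis-cyclopropane come from an enantioselective copper-carbene cyclopropanation of the (Z)-alkene. C2 follows by stereospecific inversion in the annulation. C4 is set by base equilibration to the all-trans ring. The carbinol is set by Corey–Bakshi–Shibata reduction, matched with the Felkin–Anh preference.

Key step: step 5

Assumption: the side-arm bis(oxazoline)/copper catalyst of step 3 is taken to select the alkene face of 4 as it does for (Z)-β-substituted styrenes; the ligand antipode that gives (2S,3S)-6 is the one meant.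

**Route**

Step 1
Reactants: 1 5-iodo-1,2,3-trimethoxybenzene; 2 tert-butyldimethyl(prop-2-yn-1-yloxy)silane
Product: 3 tert-butyldimethyl{[3-(3,4,5-trimethoxyphenyl)prop-2-yn-1-yl]oxy}silane
Conditions: PdCl2(PPh3)2 (2 mol %), CuI (4 mol %), Et3N, THF, 23 °C
Reagents that add atoms: none
Why: Sonogashira coupling, in which oxidative addition of the aryl iodide to zerovalent palladium, transmetallation from the copper acetylide and reductive elimination form the aryl–alkyne bond at room temperature while the silyl ether is inert to the amine base.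

Step 2
Reactants: 3 tert-butyldimethyl{[3-(3,4,5-trimethoxyphenyl)prop-2-yn-1-yl]oxy}silane
Product: 4 tert-butyldimethyl{[(2Z)-3-(3,4,5-trimethoxyphenyl)prop-2-en-1-yl]oxy}silane
Conditions: H2 (1 atm), Pd/CaCO3 poisoned with Pb(OAc)2 (Lindlar catalyst), quinoline, EtOAc, 23 °C
Reagents that add atoms: none
Why: Lindlar semihydrogenation adds H2 syn on the poisoned palladium surface and stops at the alkene, which sets the (Z)-geometry needed for a cis-cyclopropane, with quinoline holding back over-reduction and Z/E isomerisation.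

Step 3
Reactants: 4 tert-butyldimethyl{[(2Z)-3-(3,4,5-trimethoxyphenyl)prop-2-en-1-yl]oxy}silane; 5 bis(methoxycarbonyl)(phenyliodonio)methanide
Product: 6 dimethyl (2S,3S)-2-{[(tert-butyldimethylsilyl)oxy]methyl}-3-(3,4,5-trimethoxyphenyl)cyclopropane-1,1-dicarboxylate
Conditions: Cu(MeCN)4PF6 (10 mol %), dibenzyl-bridged phenyl bis(oxazoline) side-arm ligand (12 mol %), 4 Å MS, CH2Cl2, 0 °C
Reagents that add atoms: none
Why: Copper-carbene cyclopropanation by carbene transfer from an iodonium ylide, in which the electrophilic bis(methoxycarbonyl)carbene on monovalent copper adds to the electron-rich styrene-type alkene in a concerted stereospecific [2+1] step that keeps the cis relation, while the C2-symmetric ligand chooses the alkene face and so sets C2 and C3 together.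

Step 4
Reactants: 6 dimethyl (2S,3S)-2-{[(tert-butyldimethylsilyl)oxy]methyl}-3-(3,4,5-trimethoxyphenyl)cyclopropane-1,1-dicarboxylate
Product: 8 methyl (1R,5S,6S)-2-oxo-6-(3,4,5-trimethoxyphenyl)-3-oxabicyclo[3.1.0]hexane-1-carboxylate, via hydroxymethyl cyclopropane diester 7 (not isolated)
Conditions: TBAF, THF, 0 to 23 °C
Reagents that add atoms: none
Why: Fluoride-mediated silyl ether cleavage followed by spontaneous lactonisation (5-exo-trig acyl substitution), in which the freed alkoxide can reach only the ester cis to it, so C1 becomes a stereocentre of fixed configuration and the aryl group stays cis to the lactone CH2.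

Step 5
Reactants: 8 methyl (1R,5S,6S)-2-oxo-6-(3,4,5-trimethoxyphenyl)-3-oxabicyclo[3.1.0]hexane-1-carboxylate; 9 formaldehyde (charged as paraformaldehyde)
Product: 10 methyl (1S,5S,6R)-2-oxo-6-(3,4,5-trimethoxyphenyl)-3,7-dioxabicyclo[3.3.0]octane-1-carboxylate
Conditions: Sn(OTf)2 (10 mol %), paraformaldehyde (5 equiv CH2O), ClCH2CH2Cl, 23 to 40 °C
Reagents that add atoms: none
Why: Sn(OTf)2 chelates the lactone and ester carbonyls on C1 of 8 and polarises the benzylic C1–C6 bond (the temporary C4–C2 bond of the plan), the oxygen of formaldehyde released from the polymer attacks C6 from the rear of that bond in an SN2-like step (O1–C2), and the O-alkyl oxocarbenium ion so formed is captured by the tin enolate in an aldol-type step (C4–C5). The closest known reaction is the Sn(OTf)2-catalysed stereospecific [3+2] annulation of aryl cyclopropane-1,1-dicarboxylates, including 2,3-disubstituted ones, with aldehydes. The oxolane ring closes in the second bond-forming event as a 5-(enolexo)-endo-trig attack of the enolate carbon on the oxocarbenium carbon inside the ion pair. The benzylic centre (C6 of 10, C2 of the target) is set by inversion, which turns the cis aryl/CH2O relation of the cyclopropane into trans; the quaternary centre (C1 of 10) is set by the lactone tether, because only the cis-fused 5/5 bicycle can form; C5 is carried over unchanged and anchors the absolute configuration. The step needs cleavage of the benzylic C1–C6 bond rather than C1–C5, which the aryl donor secures, and capture faster than ionisation to a free benzylic cation, which is helped by the only moderately donating 3,4,5-trimethoxyphenyl ring and by the strain of the bicycle. Should some ionisation occur, the aryl group on the convex face is also the thermodynamically preferred arrangement, so reversible opening under the Lewis acid should lead to the same diastereomer.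

Step 6
Reactants: 10 methyl (1S,5S,6R)-2-oxo-6-(3,4,5-trimethoxyphenyl)-3,7-dioxabicyclo[3.3.0]octane-1-carboxylate
Product: 11 (1S,5S,6R)-6-(3,4,5-trimethoxyphenyl)-3,7-dioxabicyclo[3.3.0]octan-2-one
Conditions: LiCl, H2O, DMSO, 150 °C
Reagents that add atoms: none
Why: Krapcho dealkoxycarbonylation, in which chloride dealkylates the methyl ester by SN2 at the methyl group, the β-carbonyl carboxylate loses CO2 and the lactone enolate is protonated to the only possible cis-fused bicycle, which sets C1 while the lactone and the aryl methyl ethers survive.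

Step 7
Reactants: 12 4-bromo-1,2-dimethoxybenzene; 11 (1S,5S,6R)-6-(3,4,5-trimethoxyphenyl)-3,7-dioxabicyclo[3.3.0]octan-2-one
Product: 14 (3,4-dimethoxyphenyl)[(3S,4S,5R)-4-(hydroxymethyl)-5-(3,4,5-trimethoxyphenyl)oxolan-3-yl]methanone, via 3,4-dimethoxyphenyllithium 13 (not isolated)
Conditions: 12, n-BuLi, THF, −78 °C; then 11, −78 °C; AcOH, −78 °C
Reagents that add atoms: none
Why: Nucleophilic acyl substitution of a γ-lactone by an aryllithium made by bromine–lithium exchange, in which the lithium hemiketal alkoxide formed at −78 °C is held in the cis-fused bicycle and does not collapse to the ketone before the cold acidic quench, which should prevent a second addition and leave the three ring stereocentres untouched.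

Step 8
Reactants: 14 (3,4-dimethoxyphenyl)[(3S,4S,5R)-4-(hydroxymethyl)-5-(3,4,5-trimethoxyphenyl)oxolan-3-yl]methanone
Product: 16 [(3R,4S,5R)-4-{[(tert-butyldimethylsilyl)oxy]methyl}-5-(3,4,5-trimethoxyphenyl)oxolan-3-yl](3,4-dimethoxyphenyl)methanone, via cis silyl ether ketone 15 (not isolated)
Conditions: TBSCl, imidazole, DMF, 23 °C; then MeOH, DBU, 40 °C
Reagents that add atoms: tert-butyldimethylsilyl chloride, CC(C)(C)[Si](C)(C)Cl
Why: Silylation of the primary alcohol removes the ring-closed hemiketal tautomer, and base-mediated epimerisation through the ketone enolate then equilibrates the carbon α to the aryl ketone to the thermodynamically preferred all-trans oxolane, which relieves the cis-vicinal clash of the aroyl and silyloxymethyl groups.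

Step 9
Reactants: 16 [(3R,4S,5R)-4-{[(tert-butyldimethylsilyl)oxy]methyl}-5-(3,4,5-trimethoxyphenyl)oxolan-3-yl](3,4-dimethoxyphenyl)methanone
Product: 17 (S)-[(3R,4S,5R)-4-{[(tert-butyldimethylsilyl)oxy]methyl}-5-(3,4,5-trimethoxyphenyl)oxolan-3-yl](3,4-dimethoxyphenyl)methanol
Conditions: (3aR)-1-methyl-3,3-diphenyltetrahydro-1H,3H-pyrrolo[1,2-c][1,3,2]oxazaborole [(R)-Me-CBS] (0.2 equiv), BH3·SMe2, THF, −20 °C; MeOH
Reagents that add atoms: none
Why: Corey–Bakshi–Shibata reduction, in which the (R)-oxazaborolidine–borane complex binds the ketone anti to the aryl group and delivers hydride to the face that gives the (S)-carbinol, which is also the Felkin–Anh face of this α-branched ketone (ring carbon bearing the silyloxymethyl group as the large substituent), so reagent and substrate control are matched.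

Step 10
Reactants: 17 (S)-[(3R,4S,5R)-4-{[(tert-butyldimethylsilyl)oxy]methyl}-5-(3,4,5-trimethoxyphenyl)oxolan-3-yl](3,4-dimethoxyphenyl)methanol
Product: 18 (S)-(3,4-dimethoxyphenyl)[(3R,4S,5R)-4-(hydroxymethyl)-5-(3,4,5-trimethoxyphenyl)oxolan-3-yl]methanol
Conditions: TBAF, THF, 0 to 23 °C
Reagents that add atoms: none
Why: Fluoride-mediated desilylation driven by the Si–F bond frees the primary alcohol without touching the benzylic alcohol, the benzylic ether or any stereocentre, and gives the target.

**Compound list**

1 | 5-iodo-1,2,3-trimethoxybenzene | COc1cc(I)cc(OC)c1OC | starting material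
2 | tert-butyldimethyl(prop-2-yn-1-yloxy)silane | C#CCO[Si](C)(C)C(C)(C)C | starting material
3 | tert-butyldimethyl{[3-(3,4,5-trimethoxyphenyl)prop-2-yn-1-yl]oxy}silane | COc1cc(C#CCO[Si](C)(C)C(C)(C)C)cc(OC)c1OC | intermediate
4 | tert-butyldimethyl{[(2Z)-3-(3,4,5-trimethoxyphenyl)prop-2-en-1-yl]oxy}silane | COc1cc(/C=C\CO[Si](C)(C)C(C)(C)C)cc(OC)c1OC | intermediate
5 | bis(methoxycarbonyl)(phenyliodonio)methanide (phenyliodonium ylide of dimethyl malonate) | COC(=O)[C-](C(=O)OC)[I+]c1ccccc1 | starting material
6 | dimethyl (2S,3S)-2-{[(tert-butyldimethylsilyl)oxy]methyl}-3-(3,4,5-trimethoxyphenyl)cyclopropane-1,1-dicarboxylate (aryl cis to CH2O) | COC(=O)C1(C(=O)OC)[C@@H](CO[Si](C)(C)C(C)(C)C)[C@H]1c2cc(OC)c(OC)c(OC)c2 | intermediate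
7 | dimethyl (2S,3S)-2-(hydroxymethyl)-3-(3,4,5-trimethoxyphenyl)cyclopropane-1,1-dicarboxylate | COC(=O)C1(C(=O)OC)[C@@H](CO)[C@H]1c2cc(OC)c(OC)c(OC)c2 | intermediate
8 | methyl (1R,5S,6S)-2-oxo-6-(3,4,5-trimethoxyphenyl)-3-oxabicyclo[3.1.0]hexane-1-carboxylate (aryl cis to the lactone CH2) | COC(=O)[C@]12C(=O)OC[C@H]1[C@H]2c3cc(OC)c(OC)c(OC)c3 | intermediate
9 | formaldehyde (charged as paraformaldehyde) | C=O | starting material
10 | methyl (1S,5S,6R)-2-oxo-6-(3,4,5-trimethoxyphenyl)-3,7-dioxabicyclo[3.3.0]octane-1-carboxylate (cis-fused, aryl trans to the lactone CH2) | COC(=O)[C@@]12CO[C@@H](c3cc(OC)c(OC)c(OC)c3)[C@@H]1COC2=O | intermediate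
11 | (1S,5S,6R)-6-(3,4,5-trimethoxyphenyl)-3,7-dioxabicyclo[3.3.0]octan-2-one | O=C1OC[C@@H]2[C@H]1CO[C@H]2c1cc(OC)c(OC)c(OC)c1 | intermediate
12 | 4-bromo-1,2-dimethoxybenzene | COc1ccc(Br)cc1OC | starting material
13 | 3,4-dimethoxyphenyllithium | [Li]c1ccc(OC)c(OC)c1 | intermediate
14 | (3,4-dimethoxyphenyl)[(3S,4S,5R)-4-(hydroxymethyl)-5-(3,4,5-trimethoxyphenyl)oxolan-3-yl]methanone (open form of its bicyclic hemiketal) | COc1ccc(C(=O)[C@@H]2CO[C@@H](c3cc(OC)c(OC)c(OC)c3)[C@@H]2CO)cc1OC | intermediate
15 | [(3S,4S,5R)-4-{[(tert-butyldimethylsilyl)oxy]methyl}-5-(3,4,5-trimethoxyphenyl)oxolan-3-yl](3,4-dimethoxyphenyl)methanone | COc1ccc(C(=O)[C@@H]2CO[C@@H](c3cc(OC)c(OC)c(OC)c3)[C@@H]2CO[Si](C)(C)C(C)(C)C)cc1OC | intermediate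
16 | [(3R,4S,5R)-4-{[(tert-butyldimethylsilyl)oxy]methyl}-5-(3,4,5-trimethoxyphenyl)oxolan-3-yl](3,4-dimethoxyphenyl)methanone | COc1ccc(C(=O)[C@H]2CO[C@@H](c3cc(OC)c(OC)c(OC)c3)[C@@H]2CO[Si](C)(C)C(C)(C)C)cc1OC | intermediate
17 | (S)-[(3R,4S,5R)-4-{[(tert-butyldimethylsilyl)oxy]methyl}-5-(3,4,5-trimethoxyphenyl)oxolan-3-yl](3,4-dimethoxyphenyl)methanol | COc1ccc([C@@H](O)[C@H]2CO[C@@H](c3cc(OC)c(OC)c(OC)c3)[C@@H]2CO[Si](C)(C)C(C)(C)C)cc1OC | intermediate
18 | (S)-(3,4-dimethoxyphenyl)[(3R,4S,5R)-4-(hydroxymethyl)-5-(3,4,5-trimethoxyphenyl)oxolan-3-yl]methanol | COc1ccc([C@@H](O)[C@H]2CO[C@@H](c3cc(OC)c(OC)c(OC)c3)[C@@H]2CO)cc1OC | target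

Total step count: 10
Longest linear sequence: 10 steps (1 to 18)

**Steps most likely to fail**

Step 5. Monomeric formaldehyde may re-polymerise or hydroxymethylate the electron-rich arene faster than it intercepts the tin-bound bicycle. The strained lactone-fused cyclopropane may also ionise completely at the benzylic bond before capture, so that conversion or stereospecificity is lost. The fallback sets out from 6 and returns at 10. The monocyclic cyclopropane-1,1-diester 6 belongs to the substrate class on which the aldehyde annulation is established. It would be annulated with paraformaldehyde under Sn(OTf)2 (or AlCl3) in ClCH2CH2Cl, again with inversion at the benzylic carbon, to give dimethyl (4S,5R)-4-{[(tert-butyldimethylsilyl)oxy]methyl}-5-(3,4,5-trimethoxyphenyl)oxolane-3,3-dicarboxylate F1. TBAF in THF would then free the alkoxide, which lactonises onto the cis ester to give 10. The lactone is thus built after the oxolane instead of before it.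

Step 3. The copper carbene may discriminate poorly between the faces of a (Z)-alkene carrying an allylic silyloxy group, or be diverted through an oxonium ylide at the ether oxygen. The fallback sets out from 4 and returns at 8, and delivers the carbene intramolecularly. TBAF would give (2Z)-3-(3,4,5-trimethoxyphenyl)prop-2-en-1-ol F2. Acylation with methyl malonyl chloride (Et3N, CH2Cl2, 0 °C) would give methyl (2Z)-3-(3,4,5-trimethoxyphenyl)prop-2-en-1-yl propanedioate F3. Regitz diazo transfer with 4-acetamidobenzenesulfonyl azide and Et3N in MeCN would give methyl (2Z)-3-(3,4,5-trimethoxyphenyl)prop-2-en-1-yl 2-diazopropanedioate F4. Intramolecular cyclopropanation with Cu(MeCN)4PF6 and a tert-butyl bis(oxazoline) would then close the cyclopropane and the lactone in one event to give 8. The tether enforces the cis fusion and the (Z)-alkene places the aryl group cis to the lactone CH2. The enantiomeric purity of 8 could be raised by recrystallisation if needed.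

Step 7. The ketone may be released before the quench and take up a second aryllithium, or the aryllithium may enolise the lactone instead of adding. The fallback sets out from 11 and returns at 15. Aminolysis of the lactone with Me(MeO)NH·HCl and AlMe3 in CH2Cl2 would give (3S,4S,5R)-4-(hydroxymethyl)-N-methoxy-N-methyl-5-(3,4,5-trimethoxyphenyl)oxolane-3-carboxamide F5. Silylation (TBSCl, imidazole, DMF) would give (3S,4S,5R)-4-{[(tert-butyldimethylsilyl)oxy]methyl}-N-methoxy-N-methyl-5-(3,4,5-trimethoxyphenyl)oxolane-3-carboxamide F6. Addition of 13 at −78 °C to this Weinreb amide stops at the chelated tetrahedral intermediate and would give 15 on work-up. Compound 15 is then epimerised with DBU to 16 as in step 8.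

**Further compounds**

F1 | step 5 | dimethyl (4S,5R)-4-{[(tert-butyldimethylsilyl)oxy]methyl}-5-(3,4,5-trimethoxyphenyl)oxolane-3,3-dicarboxylate | COC(=O)C1(C(=O)OC)CO[C@@H](c2cc(OC)c(OC)c(OC)c2)[C@@H]1CO[Si](C)(C)C(C)(C)C
F2 | step 3 | (2Z)-3-(3,4,5-trimethoxyphenyl)prop-2-en-1-ol | COc1cc(/C=C\CO)cc(OC)c1OC
F3 | step 3 | methyl (2Z)-3-(3,4,5-trimethoxyphenyl)prop-2-en-1-yl propanedioate | COC(=O)CC(=O)OC/C=C\c1cc(OC)c(OC)c(OC)c1
F4 | step 3 | methyl (2Z)-3-(3,4,5-trimethoxyphenyl)prop-2-en-1-yl 2-diazopropanedioate | COC(=O)C(=[N+]=[N-])C(=O)OC/C=C\c1cc(OC)c(OC)c(OC)c1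
F5 | step 7 | (3S,4S,5R)-4-(hydroxymethyl)-N-methoxy-N-methyl-5-(3,4,5-trimethoxyphenyl)oxolane-3-carboxamide | CON(C)C(=O)[C@@H]1CO[C@@H](c2cc(OC)c(OC)c(OC)c2)[C@@H]1CO
F6 | step 7 | (3S,4S,5R)-4-{[(tert-butyldimethylsilyl)oxy]methyl}-N-methoxy-N-methyl-5-(3,4,5-trimethoxyphenyl)oxolane-3-carboxamide | CON(C)C(=O)[C@@H]1CO[C@@H](c2cc(OC)c(OC)c(OC)c2)[C@@H]1CO[Si](C)(C)C(C)(C)C
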